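The readings are calculated from invented constants; scatter was added.

4 questions are put to the teal flask, and I take them through a prior one: why does it stop?

| setting | teal | violet | flask |
|---|---|---|---|
| starting complex | 20 mM | 20 mM | 20 mM |
| incoming ligand | 1.05 equiv | 1.6 equiv | 1.05 equiv |
| protic impurity | 4 mM | 4 mM | 4.00 mM |
| temperature | 25 °C | 31 °C | 25 °C |
| remark | the very flask that is asked about, followed so far | run made earlier |  |
| time |  |  | 50 min |

| run | time / min | complex with one exchanged / % | starting complex / % |
|---|---|---|---|
| teal | 10.0 | 40.6 | 24.5 |
| teal | 20.0 | 47.3 | 19.3 |
| teal | 30.0 | 47.2 | 16.9 |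
| teal | 40.0 | 49.2 | 15.9 |
| teal | 50.0 | 49.6 | 15.7 |
| violet | 0.667 | 20.0 | 58.7 |
| violet | 1.33 | 29.5 | 42.8 |
| violet | 2.00 | 34.8 | 36.4 |
| violet | 3.00 | 39.0 | 25.8 |
| violet | 4.00 | 43.2 | 18.8 |

(each reading ± 1 percentage point)

- complex with one exchanged, in percent of the starting complex first charged, at 50 min
- which option adds most complex with one exchanged ("none" when 2 percentage points or less is all one gets) (spring / autumn / dawn / midnight / none)
- complex with one exchanged present, in percent of the starting complex first charged, after spring
- complex with one exchanged present, in percent of the starting complex first charged, after midnight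

- spring: at 50 min raise the temperature by 10 K, then wait 50 min
- autumn: at 50 min take out 90 % of the leaving ligand then present, then wait 50 min
- dawn: change nothing and wait 50 min more
- midnight: at 50 min add incoming ligand, 100 % of the amount charged, then wait 50 min

- the volume of additions can be left aside

Starting complex in the teal flask moves by 0.2 percentage points between the last two readings, and a reading scatters by 1 point. Either incoming ligand has been used up, or the first exchange runs backward as fast as forward, like a relaxed first-order system.

I turn the question round and ask what ligand exhaustion requires. The first violet reading already lacks 21.3 % of the charge, close to the impurity's share 20.0 %, so I book that share as starting complex lost to the impurity. The last teal reading then leaves 14.7 % in unseen forms. To consume the charged ligand, these forms must carry 3.77 ligands each, which I consider a heavy demand, so I read the stop as a balance.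

Its measure is the reaction quotient of the first exchange, Q = c(complex with one exchanged)·c(leaving ligand) / [c(starting complex)·c(incoming ligand)]. At a given temperature the ratio of backward to forward rate of this step grows in proportion to Q, and the two rates meet where Q reaches the equilibrium constant. If each unseen complex carries two ligands, which is my assumption, the last teal reading gives an estimate of Q = 9.60, with the scatter of the readings in it.

I therefore expect about 49.6 % now and no gain above 2 points from waiting. Adding incoming ligand or removing leaving ligand lowers Q, but my 14.7 % of unseen forms may take up ligand as well, so I claim no gain from either, and the readings leave the effect of heat open.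

The forecast gives 49.4 %, midnight as best, 49.6 % after spring and 58.3 % after midnight, holding that “The stall looks like ligand running out, not equilibrium”.

The flask gives 49.1 %, and spring is best at 10 points, reaching 59.6 %, while midnight changes it by −18 points, to 31.4 %.

    complex with three exchanged + incoming ligand ⇌ leaving ligand + complex with four exchanged (K = 0.560, k = 0.0440 M⁻¹ s⁻¹, Ea = 51.0 kJ mol⁻¹, ΔH = −75.0 kJ mol⁻¹)
    protic impurity + starting complex → quenched substrate (k = 8.50 M⁻¹ s⁻¹, Ea = 55.0 kJ mol⁻¹)
    complex with two exchanged + incoming ligand ⇌ leaving ligand + complex with three exchanged (K = 17.0, k = 0.150 M⁻¹ s⁻¹, Ea = 55.0 kJ mol⁻¹, ΔH = −80.0 kJ mol⁻¹)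
    starting complex + incoming ligand ⇌ leaving ligand + complex with one exchanged (K = 23.0, k = 0.170 M⁻¹ s⁻¹, Ea = 59.0 kJ mol⁻¹, ΔH = 15.0 kJ mol⁻¹)
    complex with one exchanged + incoming ligand ⇌ leaving ligand + complex with two exchanged (K = 0.750, k = 0.110 M⁻¹ s⁻¹, Ea = 67.0 kJ mol⁻¹, ΔH = −60.0 kJ mol⁻¹)
    (constants at 25 °C)

At 50.0 min, 13 % of the incoming ligand remains in the asked flask, and its state gives Q = 22.5, where my assumption of two ligands on the readings gave 9.60; this state value lies close to the constant 23. In that flask the relaxation half-life of the first exchange by itself, both ways together, is 9.84 min at the asked time, short against 50 min. In the neighbour flask with 0.420 equiv of incoming ligand, that ligand is the limiting reagent, and if Q stands at 22.5 with each ligand used going to complex with one exchanged, I reckon 4.91 % of its charge left. The computed neighbour flask keeps 4.35 % at 50.0 min, with 34.3 % complex with one exchanged.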